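- The constants put substrate + double product → side product lowest of the four, and lowest in activation energy too, so I watch that arrow.

    substrate + reagent → mono adduct (k1 = 0.032 /M/s, Ea1 = 66.0 kJ/mol)
    reagent + mono adduct → double product (k2 = 0.061 /M/s, Ea2 = 57.0 kJ/mol)
    mono adduct + capture agent → trapped intermediate (k3 = 0.0048 /M/s, Ea3 = 52.0 kJ/mol)
    substrate + double product → side product (k4 = 0.0037 /M/s, Ea4 = 48.0 kJ/mol)
    (constants at 25 °C)

common to all: substrate 0.050 M; reagent 0.0550 M; capture agent 0.0150 M; time 80 min
- alder: temperature 25 °C
- elm: temperature 75 °C
- ash: temperature 50 °C

1. which of these there is most of at the end, counted by the substrate in it, alder (substrate / side product / mono adduct / double product / trapped intermediate)
2. which of these there is most of at the end, counted by the substrate in it, elm (substrate / side product / mono adduct / double product / trapped intermediate)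
3. which of these there is most of at the end, counted by the substrate in it, ash (substrate / side product / mono adduct / double product / trapped intermediate)
4. amount of the one of these that there is most of at the end, in percent of the substrate charged, alder
5. amount of the one of these that there is most of at the end, in percent of the substrate charged, elm
6. amount of the one of these that there is most of at the end, in percent of the substrate charged, ash

- percent here means substrate units held: one side product counts as two
- the list of constants is for 25 °C, to be carried to other temperatures by the activation energies

- I first switch the side step off in my head: each double product takes two reagents, so the reagent charge caps double product at 55.0 % of the substrate.
- Then I make the side step instantaneous: each double product meets a substrate at once, and each side product holds two of each. The reagent stands at 1.10 equivalents, more than the one needed, so the reagent balance puts the ceiling for side product at 100 %. That is a ceiling and not a yield, since capture agent, charged at 30.0 % of the substrate, can divert mono adduct into trapped intermediate.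
- The real flask lies between these two, and I place it by the side count: step 4's constant times charged substrate times time, the number of lifetimes a double product gets against charged substrate. Substrate falls during the run, so the count reads high.
- For alder the count is 0.888, or −0.0516 in powers of ten.
- Step 1 counted the same way, with charged reagent, gives 8.45 in alder, about ten times the side count. So in alder double product forms first and the side step trails.
- Warming adds 0.651 powers of ten for ash, giving a side count of 3.97.
- Warming adds 1.21 powers of ten for elm, giving a side count of 14.3.
- I commit to this: alder, with a count below one, ends with double product on top, under its cap. Ash and elm, with counts above one, end with side product on top. My reckoning gives winners and bounds, not finer amounts.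
- The forecast says double product at 35 % for alder, side product at 59 % for elm and side product at 45 % for ash, on the ground that “leftover substrate combines with double product”.
- Alder ends with double product on top at 34.1 %, elm with side product at 52.4 %, and ash with side product at 40.6 %. Double product and side product stand level at 35.8 °C, where the side count is 1.75. A repeat of alder at 0 °C has a side count of 0.151, less than one, and that flask ends with 1.75 % side product.

The rate constants were set for the occasion; the run is a simulation.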